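**Strategy**

Everything rests on one disconnection: the acyclic Z unit O–CH=C(Ar)–CH2OH, which joins the 1-oxyethyl arm at C6 of the chromene ring to the cresol ring, is the base-opened isomer of an oxirane bearing aryl and alkoxymethyl on one carbon, and that oxirane is the methylene adduct of the ketone ArC(=O)CH2OR. In one flask a sulfur ylide adds the CH2 to the C=O group and closes the three-membered ring, then a lithium amide removes an OCH2 proton so that ring strain breaks the benzylic C–O bond, which moves the oxygen onto the new CH2 and sets the Z alkene. The precursor is this ketone with R = (S)-1-(7-methoxy-2,2-dimethylchromen-6-yl)ethyl and the phenol masked as its triisopropylsilyl ether.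

Key step: step 6

Remark: compounds 1, 4, 6 and 11 are taken as commercial; the ketone is assembled by Weinreb amide chemistry and not by carbene O–H insertion, because a metal carbenoid ortho to a silyloxy group and near the chromene C3=C4 bond would have intramolecular oxonium ylide formation and cyclopropanation open to it.

**Route**

Step 1
Reactants: 1 7-methoxy-2,2-dimethyl-2H-chromene
Product: 2 1-(7-methoxy-2,2-dimethyl-2H-chromen-6-yl)ethanone
Conditions: AcCl, SnCl4, CH2Cl2, −78 → −40 °C; cold aq. NaHCO3
Reagents that add atoms: acetyl chloride, CC(=O)Cl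
Why: Friedel–Crafts acylation at C6, the ring position para to the pyran oxygen and ortho to the methoxy group (C8 lies between two oxygens and is hindered), should outrun reaction at the C3=C4 alkene when the preformed AcCl–SnCl4 complex is used cold and the mixture is quenched into base before warming.

Step 2
Reactants: 2 1-(7-methoxy-2,2-dimethyl-2H-chromen-6-yl)ethanone
Product: 3 (S)-1-(7-methoxy-2,2-dimethyl-2H-chromen-6-yl)ethanol
Conditions: H2 (8 atm), RuCl2[(R)-xylbinap][(R)-daipen] (0.2 mol%), KOtBu (2 mol%), iPrOH, 25 °C
Reagents that add atoms: none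
Why: Noyori asymmetric hydrogenation with a RuH2(diphosphine)(diamine) catalyst transfers hydride and proton to the C=O group in an outer-sphere step that leaves the chromene C=C bond untouched and needs no acid, and the (R)-XylBINAP/(R)-DAIPEN pair, the mirror image of the one that gives (R)-1-arylethanols, should set the S configuration by catalyst control, ortho-substituted aryl methyl ketones being good substrates.

Step 3
Reactants: 3 (S)-1-(7-methoxy-2,2-dimethyl-2H-chromen-6-yl)ethanol; 4 2-chloro-N-methoxy-N-methylacetamide
Product: 5 (S)-N-methoxy-2-[1-(7-methoxy-2,2-dimethyl-2H-chromen-6-yl)ethoxy]-N-methylacetamide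
Conditions: NaH, THF/DMF, 0 °C; then 4, Bu4NI (cat.), 0 → 25 °C
Reagents that add atoms: 2-chloro-N-methoxy-N-methylacetamide (compound 4), CON(C)C(=O)CCl
Why: Williamson ether synthesis: the sodium alkoxide of 3 displaces halide from the α-halo amide (iodide catalysis) by SN2 at CH2, the Weinreb amide carbonyl being inert to alkoxide, and since no bond to the stereocentre is broken the S configuration is kept.

Step 4
Reactants: 6 2-bromo-5-methylphenol
Product: 7 (2-bromo-5-methylphenoxy)triisopropylsilane
Conditions: TIPSCl, imidazole, DMF, 25 °C
Reagents that add atoms: triisopropylsilyl chloride, CC(C)[Si](Cl)(C(C)C)C(C)C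
Why: Routine silylation of a phenol with a silyl chloride and imidazole in DMF, which leaves the aryl bromide untouched.

Step 5
Reactants: 7 (2-bromo-5-methylphenoxy)triisopropylsilane; 5 (S)-N-methoxy-2-[1-(7-methoxy-2,2-dimethyl-2H-chromen-6-yl)ethoxy]-N-methylacetamide
Product: 10 (S)-2-[1-(7-methoxy-2,2-dimethyl-2H-chromen-6-yl)ethoxy]-1-[4-methyl-2-(triisopropylsilyloxy)phenyl]ethanone, via aryl Grignard reagent 8 (not isolated), via magnesium hemiaminal chelate 9 (not isolated)
Conditions: 7, Mg, THF, 50 °C; then 5, THF, 0 → 25 °C; then H2O
Reagents that add atoms: none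
Why: Weinreb ketone synthesis: magnesium inserts into the C–Br bond, the aryl Grignard reagent adds once to the amide to give a five-membered N-methoxy magnesium chelate that collapses to the ketone only on aqueous work-up, and an aryl–magnesium bond, unlike an aryl–lithium bond, should not draw the ortho silyl group from oxygen to carbon.

Step 6
Reactants: 10 (S)-2-[1-(7-methoxy-2,2-dimethyl-2H-chromen-6-yl)ethoxy]-1-[4-methyl-2-(triisopropylsilyloxy)phenyl]ethanone; 11 trimethylsulfonium iodide
Product: 14 (Z)-3-[(S)-1-(7-methoxy-2,2-dimethyl-2H-chromen-6-yl)ethoxy]-2-[4-methyl-2-(triisopropylsilyloxy)phenyl]prop-2-en-1-ol, via dimethylsulfonium methylide 12 (not isolated), via oxirane 13 (not isolated)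
Conditions: 11, n-BuLi, THF, −10 °C; add 10, −10 → 0 °C; then LiNEt2 (from Et2NH, n-BuLi), THF, −20 → 20 °C; then H2O
Reagents that add atoms: trimethylsulfonium iodide (compound 11), C[S+](C)C.[I-]
Why: Ylide 12, made from 11 with slightly less than one equivalent of n-BuLi so that no free base meets the enolisable ketone, adds to the carbonyl carbon of 10 and the betaine alkoxide displaces dimethyl sulfide by 3-exo-tet attack on the sulfur-bound CH2, which closes oxirane 13 and places the former carbonyl oxygen on the new carbon (Corey–Chaykovsky epoxidation). LiNEt2 then binds the oxirane oxygen and takes one OCH2 proton syn to the benzylic C–O bond through a six-membered transition state, and release of ring strain breaks that bond to give the lithium alkoxide of 14; this is the lithium amide isomerisation of an epoxide to an allylic alcohol, whose closest precedent on this substrate class is the base-promoted conversion of alkoxymethyl oxiranes into γ-hydroxy enol ethers. Regiochemistry is not in question because the OCH2 protons are the only hydrogens β to the benzylic C–O bond and the other oxirane carbon has no β-hydrogen, while attack of the amide on the oxirane CH2 is slowed by the adjacent fully substituted carbon. No lasting stereocentre is created, since the oxirane carbon forms as both epimers and becomes sp2, so the element to be controlled is the alkene geometry, which must be Z. With the abstracted proton syn to the oxirane oxygen, the pinched three-membered ring leaves the aryl group almost eclipsed with one remaining position on the OCH2 carbon and an open sector beside the ring CH2, so the bulky 1-arylethoxy group should take the open sector and the hydrogen the place next to the twisted ortho-silyloxyaryl ring, which sets the ether oxygen cis to CH2O, and a lithium bridging the ether oxygen and the departing oxirane oxygen points the same way. The benzylic C–H of the stereocentre is a tertiary ether proton on an electron-rich ring with no lithium-bound oxygen placed to deliver the amide to it, the bulky triisopropylsilyl group resists attack at silicon, and telescoping avoids isolating 13, which would be prone to Meinwald rearrangement on silica.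

Step 7
Reactants: 14 (Z)-3-[(S)-1-(7-methoxy-2,2-dimethyl-2H-chromen-6-yl)ethoxy]-2-[4-methyl-2-(triisopropylsilyloxy)phenyl]prop-2-en-1-ol
Product: 15 (Z)-3-[(S)-1-(7-methoxy-2,2-dimethyl-2H-chromen-6-yl)ethoxy]-2-(2-hydroxy-4-methylphenyl)prop-2-en-1-ol
Conditions: Bu4NF, AcOH (1:1), THF, 0 °C; pH 7 work-up
Reagents that add atoms: none
Why: Fluoride attacks silicon and expels the phenoxide, while the acetic acid buffer keeps the medium near neutral so that the acid-labile enol ether, the allylic alcohol and the benzylic ether survive, and any silyl group that had moved to the primary oxygen in step 6 is removed by the same reagent.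

**Compound list**

1 | 7-methoxy-2,2-dimethyl-2H-chromene | COc1ccc2C=CC(C)(C)Oc2c1 | starting material
2 | 1-(7-methoxy-2,2-dimethyl-2H-chromen-6-yl)ethanone | COc1cc2c(cc1C(C)=O)C=CC(C)(C)O2 | intermediate
3 | (S)-1-(7-methoxy-2,2-dimethyl-2H-chromen-6-yl)ethanol | COc1cc2c(cc1[C@H](C)O)C=CC(C)(C)O2 | intermediate
4 | 2-chloro-N-methoxy-N-methylacetamide | CON(C)C(=O)CCl | starting material
5 | (S)-N-methoxy-2-[1-(7-methoxy-2,2-dimethyl-2H-chromen-6-yl)ethoxy]-N-methylacetamide | COc1cc2c(cc1[C@H](C)OCC(=O)N(C)OC)C=CC(C)(C)O2 | intermediate
6 | 2-bromo-5-methylphenol | Cc1ccc(Br)c(O)c1 | starting material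
7 | (2-bromo-5-methylphenoxy)triisopropylsilane | Cc1ccc(Br)c(O[Si](C(C)C)(C(C)C)C(C)C)c1 | intermediate
8 | [4-methyl-2-(triisopropylsilyloxy)phenyl]magnesium bromide (not isolated) | Cc1ccc([Mg]Br)c(O[Si](C(C)C)(C(C)C)C(C)C)c1 | intermediate
9 | bromomagnesium salt of the N-methoxy-N-methyl hemiaminal from 8 and 5, S at the benzylic ether carbon, both configurations at the transient hemiaminal carbon (not isolated) | COc1cc2c(cc1[C@H](C)OCC(O[Mg]Br)(N(C)OC)c1ccc(C)cc1O[Si](C(C)C)(C(C)C)C(C)C)C=CC(C)(C)O2 | intermediate
10 | (S)-2-[1-(7-methoxy-2,2-dimethyl-2H-chromen-6-yl)ethoxy]-1-[4-methyl-2-(triisopropylsilyloxy)phenyl]ethanone | COc1cc2c(cc1[C@H](C)OCC(=O)c1ccc(C)cc1O[Si](C(C)C)(C(C)C)C(C)C)C=CC(C)(C)O2 | intermediate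
11 | trimethylsulfonium iodide | C[S+](C)C.[I-] | starting material
12 | dimethylsulfonium methylide (not isolated) | C[S+](C)[CH2-] | intermediate
13 | 2-{[(S)-1-(7-methoxy-2,2-dimethyl-2H-chromen-6-yl)ethoxy]methyl}-2-[4-methyl-2-(triisopropylsilyloxy)phenyl]oxirane, both epimers at the oxirane carbon (not isolated) | COc1cc2c(cc1[C@H](C)OCC1(CO1)c1ccc(C)cc1O[Si](C(C)C)(C(C)C)C(C)C)C=CC(C)(C)O2 | intermediate
14 | (Z)-3-[(S)-1-(7-methoxy-2,2-dimethyl-2H-chromen-6-yl)ethoxy]-2-[4-methyl-2-(triisopropylsilyloxy)phenyl]prop-2-en-1-ol | COc1cc2c(cc1[C@H](C)O/C=C(\CO)c1ccc(C)cc1O[Si](C(C)C)(C(C)C)C(C)C)C=CC(C)(C)O2 | intermediate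
15 | (Z)-3-[(S)-1-(7-methoxy-2,2-dimethyl-2H-chromen-6-yl)ethoxy]-2-(2-hydroxy-4-methylphenyl)prop-2-en-1-ol | COc1cc2c(cc1[C@H](C)O/C=C(\CO)c1ccc(C)cc1O)C=CC(C)(C)O2 | target

**Step count and risks**

Total steps: 7. Longest linear sequence: 6 steps (1 → 2 → 3 → 5 → 10 → 14 → 15); step 4 is a one-step side branch.

Steps most likely to fail:

Step 6. The syn-elimination may discriminate too weakly between the two OCH2 protons and give a mixture of enol ether geometries. The amide may also open or metalate the oxirane CH2. Fallback, setting out from 7 and 3 and coming back to the route at 15: Grignard reagent 8, made from 7 as in step 5, is added in excess to propargyl alcohol with catalytic CuI (copper monoiodide) in THF. Anti-carbomagnesiation puts the aryl group on the internal carbon and leaves a vinyl–magnesium bond held cis to CH2O by the alkoxide, so an iodine quench should give (Z)-3-iodo-2-[4-methyl-2-(triisopropylsilyloxy)phenyl]prop-2-en-1-ol F1. TBSCl and imidazole convert it into the tert-butyldimethylsilyl ether of this iodo alcohol F2. An Ullmann-type C–O coupling of this vinyl iodide with alcohol 3 (CuI, 3,4,7,8-tetramethyl-1,10-phenanthroline, Cs2CO3, toluene, 80 °C), which retains alkene geometry, should give the O-tert-butyldimethylsilyl, O-triisopropylsilyl bis-ether of the target F3. Bu4NF/AcOH as in step 7 then removes both silyl groups to give 15.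

Step 1. Acid may oligomerise the chromene through its C4 cation, or the acylium ion may attack C3 of the alkene in place of C6 of the ring. Fallback, setting out from 1 and coming back at 2: Vilsmeier–Haack formylation (POCl3, DMF), whose chloroiminium electrophile is mild toward the alkene, should give 7-methoxy-2,2-dimethyl-2H-chromene-6-carbaldehyde F4. MeMgBr in THF then gives racemic 1-(7-methoxy-2,2-dimethyl-2H-chromen-6-yl)ethanol F5, and MnO2 in CH2Cl2 oxidises this benzylic alcohol to ketone 2.

Step 5. Magnesium insertion into the hindered, electron-rich bromide may be sluggish, or the hindered Grignard reagent may deprotonate the amide α-CH2 in competition with addition. Fallback, setting out from 6 and 5 and coming back at 10: free bromophenol 6 with two equivalents of n-BuLi (Et2O, 0 °C) gives lithium 2-lithio-5-methylphenoxide F6 by deprotonation and bromine–lithium exchange, with no silyl group present to migrate. This more nucleophilic aryllithium adds to amide 5 at −78 °C and gives, after work-up, (S)-1-(2-hydroxy-4-methylphenyl)-2-[1-(7-methoxy-2,2-dimethyl-2H-chromen-6-yl)ethoxy]ethanone F7. TIPSCl and imidazole in DMF then silylate the phenol to give 10.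

**Further compounds**

F1 | step 6 | (Z)-3-iodo-2-[4-methyl-2-(triisopropylsilyloxy)phenyl]prop-2-en-1-ol | I/C=C(\CO)c1ccc(C)cc1O[Si](C(C)C)(C(C)C)C(C)C
F2 | step 6 | tert-butyldimethylsilyl ether of (Z)-3-iodo-2-[4-methyl-2-(triisopropylsilyloxy)phenyl]prop-2-en-1-ol | I/C=C(\CO[Si](C)(C)C(C)(C)C)c1ccc(C)cc1O[Si](C(C)C)(C(C)C)C(C)C
F3 | step 6 | O-tert-butyldimethylsilyl, O-triisopropylsilyl bis-ether of the target, S at the benzylic carbon, Z alkene | COc1cc2c(cc1[C@H](C)O/C=C(\CO[Si](C)(C)C(C)(C)C)c1ccc(C)cc1O[Si](C(C)C)(C(C)C)C(C)C)C=CC(C)(C)O2
F4 | step 1 | 7-methoxy-2,2-dimethyl-2H-chromene-6-carbaldehyde | COc1cc2c(cc1C=O)C=CC(C)(C)O2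
F5 | step 1 | racemic 1-(7-methoxy-2,2-dimethyl-2H-chromen-6-yl)ethanol | COc1cc2c(cc1C(C)O)C=CC(C)(C)O2
F6 | step 5 | lithium 2-lithio-5-methylphenoxide | Cc1ccc([Li])c(O[Li])c1
F7 | step 5 | (S)-1-(2-hydroxy-4-methylphenyl)-2-[1-(7-methoxy-2,2-dimethyl-2H-chromen-6-yl)ethoxy]ethanone | COc1cc2c(cc1[C@H](C)OCC(=O)c1ccc(C)cc1O)C=CC(C)(C)O2
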